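**Retrosynthetic overview**
1. Target ⇐ benzyl ether of the target (hydrogenolysis) ⇐ hydroxyl-directed epoxidation of the C2=C3 cyclopentene ⇐ acylation of the C7 alcohol.
2. Key step: the acyclic enal–enone 18 closes both rings in one operation. An NHC turns the enal into a homoenolate whose β-carbon (C3a) adds to the enone β-carbon (C8a), forming the seven-membered ring first.
3. Aldol closure (C3 to C2), β-lactonisation and loss of CO2 then give the five-membered ring with the C2=C3 alkene; the oxirane is made last.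
4. 18 ⇐ Wittig (enal) and cross-metathesis (enone) on a chain whose C7/C8 centres come from an anti-selective γ-isopropylallylboration.
5. C5 comes from a catalytic asymmetric allylation of 4,4-dimethoxybutan-2-one.

Numbering: ring positions follow azulene (C1–C3, C3a, C4–C8, C8a); α is the face that carries the epoxide oxygen in the target (5-OH, 7-ester and 8-isopropyl are α; H-3a is β, H-8a is α).

Assumption: the sense of induction in step 1 is taken from the large/small-substituent model of the catalyst; if the mirror-image alcohol forms, the enantiomeric ligand is used.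

**Step 1**
Reactants: 1 4,4-dimethoxybutan-2-one; 2 allylboronic acid pinacol ester
Product: 4 (3S)-1,1-dimethoxy-3-methylhex-5-en-3-ol, via O-pinacolboryl ether 3 (not isolated)
Conditions: CuF2·2H2O (3 mol %), (R,R)-iPr-DuPHOS (6 mol %), La(OiPr)3 (4.5 mol %), DMF, −40 °C; aq. work-up
Reagents that add atoms: allylboronic acid pinacol ester 2, C=CCB1OC(C)(C)C(C)(C)O1
Why: Copper-catalysed enantioselective allylboration of a methyl ketone, in which the chiral allylcopper distinguishes CH3 from CH2CH(OMe)2 and sets the tertiary carbinol that becomes C5; any minor enantiomer becomes a separable diastereomer after step 3.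

**Step 2**
Reactants: 4 (3S)-1,1-dimethoxy-3-methylhex-5-en-3-ol
Product: 6 (3S)-3-hydroxy-5,5-dimethoxy-3-methylpentanal, via secondary ozonide 5 (not isolated)
Conditions: O3, CH2Cl2, −78 °C; PPh3, −78 → 20 °C; used crude
Reagents that add atoms: ozone, [O-][O+]=O
Why: Ozonolysis with reductive work-up cleaves the only alkene to the aldehyde (C7) and leaves the acetal and the tertiary carbinol untouched.

**Step 3**
Reactants: 6 (3S)-3-hydroxy-5,5-dimethoxy-3-methylpentanal; 7 (E)-4-methylpent-2-ene; 8 (−)-B-methoxydiisopinocampheylborane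
Product: 12 (3S,5R,6S)-1,1-dimethoxy-3-methyl-6-(propan-2-yl)oct-7-ene-3,5-diol, via allylpotassium reagent 9 (not isolated), via allylborane reagent 10 (not isolated), via borinate ester 11 (not isolated)
Conditions: 7, n-BuLi, KOtBu, THF, −78 → −50 °C; 8, −78 °C; BF3·OEt2; 6 (0.5 equiv), −78 °C; NaOH, H2O2, 0 → 20 °C
Reagents that add atoms: (E)-4-methylpent-2-ene 7, C/C=C/C(C)C
Why: Brown-type (E)-γ-alkylallylboration through a closed chair (Zimmerman–Traxler) transition state gives the anti adduct, and the isopinocampheyl groups from (+)-α-pinene direct attack to the Si face of the aldehyde, so C7 (R) and C8 (S) are set under reagent control.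

**Step 4**
Reactants: 12 (3S,5R,6S)-1,1-dimethoxy-3-methyl-6-(propan-2-yl)oct-7-ene-3,5-diol; 13 but-3-en-2-one
Product: 14 (3E,5S,6R,8S)-6,8-dihydroxy-10,10-dimethoxy-8-methyl-5-(propan-2-yl)dec-3-en-2-one
Conditions: 13 (5 equiv), second-generation Hoveyda–Grubbs catalyst RuCl2(H2IMes)(=CH-C6H4-2-OiPr) (5 mol %; H2IMes = 1,3-dimesityl-4,5-dihydroimidazol-2-ylidene), CH2Cl2, 40 °C
Reagents that add atoms: but-3-en-2-one 13, CC(=O)C=C
Why: Olefin cross-metathesis of the single terminal alkene with the electron-poor partner gives the E-enone; no stereocentre is touched, and 14 is kept neutral and silylated at once.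

**Step 5**
Reactants: 14 (3E,5S,6R,8S)-6,8-dihydroxy-10,10-dimethoxy-8-methyl-5-(propan-2-yl)dec-3-en-2-one
Product: 16 (3S,5R,6S,7E)-3-methyl-9-oxo-6-(propan-2-yl)-3,5-bis(triethylsilyloxy)dec-7-enal, via lutidinium acetal salt 15 (not isolated)
Conditions: TESOTf (4 equiv), 2,6-lutidine (6 equiv), CH2Cl2, −78 → 0 °C; H2O
Reagents that add atoms: triethylsilyl trifluoromethanesulfonate, CC[Si](CC)(CC)OS(=O)(=O)C(F)(F)F; water, O
Why: The silyl triflate first silylates both hydroxyls and then converts the dimethyl acetal into a pyridinium N,O-acetal salt that water hydrolyses to the aldehyde (Fujioka-type acetal cleavage); silylating the C7 hydroxyl first prevents lactol formation.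

**Step 6**
Reactants: 16 (3S,5R,6S,7E)-3-methyl-9-oxo-6-(propan-2-yl)-3,5-bis(triethylsilyloxy)dec-7-enal; 17 (triphenylphosphoranylidene)acetaldehyde
Product: 18 (2E,5R,7R,8S,9E)-5-methyl-11-oxo-8-(propan-2-yl)-5,7-bis(triethylsilyloxy)dodeca-2,9-dienal
Conditions: 17 (1.3 equiv), toluene, 60 °C
Reagents that add atoms: (triphenylphosphoranylidene)acetaldehyde 17, O=CC=P(c1ccccc1)(c1ccccc1)c1ccccc1
Why: Wittig olefination with the stabilised formyl ylide gives the E-enal at the aldehyde and leaves the less electrophilic enone alone.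

**Step 7**
Reactants: 18 (2E,5R,7R,8S,9E)-5-methyl-11-oxo-8-(propan-2-yl)-5,7-bis(triethylsilyloxy)dodeca-2,9-dienal
Product: 21 (3aS,5R,7R,8S,8aR)-2,5-dimethyl-8-(propan-2-yl)-1,3a,4,5,6,7,8,8a-octahydroazulene-5,7-diol, via β-lactone 19 (not isolated), via bis-silyl cyclopentene 20 (not isolated)
Conditions: IMes (1,3-dimesitylimidazol-2-ylidene, 10 mol %), toluene, 0.01 M, 25 → 40 °C; 110 °C; Bu4NF, THF, 25 °C
Reagents that add atoms: none
Why: Proposed new method: an intramolecular, seven-ring-forming version of the Nair–Bode carbene-catalysed homoenolate annulation of enals with enones (known between two molecules to give trans-3,4-disubstituted cyclopentenes or, with alkyl ketones, the fused β-lactones); the carbene adds to the enal, the Breslow intermediate reacts as a homoenolate whose β-carbon C3a adds 7-exo to the enone β-carbon C8a (both carbons are electrophilic in 18), the enol azolium then closes C3 onto the C2 ketone by aldol reaction, the tertiary alkoxide acylates to release the carbene as β-lactone 19, and heating expels CO2 to leave the C2=C3 alkene; C8a is set anti to the isopropyl group by allylic 1,3-strain in the enone and C3a trans to it in a chair-like transition state with the three carbon substituents equatorial, which is the trans ring fusion of the target, and fluoride then removes both silyl groups.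

**Step 8**
Reactants: 21 (3aS,5R,7R,8S,8aR)-2,5-dimethyl-8-(propan-2-yl)-1,3a,4,5,6,7,8,8a-octahydroazulene-5,7-diol; 22 3-(benzyloxy)-4-methoxybenzoic acid
Product: 23 (3aS,5R,7R,8S,8aR)-5-hydroxy-2,5-dimethyl-8-(propan-2-yl)-1,3a,4,5,6,7,8,8a-octahydroazulen-7-yl 3-(benzyloxy)-4-methoxybenzoate
Conditions: 22 (1.5 equiv), DCC (1.6 equiv), DMAP (1 equiv), CH2Cl2, 25 → 40 °C
Reagents that add atoms: 3-(benzyloxy)-4-methoxybenzoic acid 22, COc1ccc(C(=O)O)cc1OCc1ccccc1
Why: Steglich esterification acylates the secondary C7 hydroxyl while the tertiary C5 hydroxyl is inert; C7 keeps its configuration because its C–O bond is not broken.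

**Step 9**
Reactants: 23 (3aS,5R,7R,8S,8aR)-5-hydroxy-2,5-dimethyl-8-(propan-2-yl)-1,3a,4,5,6,7,8,8a-octahydroazulen-7-yl 3-(benzyloxy)-4-methoxybenzoate
Product: 24 (2R,3S,3aS,5R,7R,8S,8aR)-2,3-epoxy-5-hydroxy-2,5-dimethyl-8-(propan-2-yl)decahydroazulen-7-yl 3-(benzyloxy)-4-methoxybenzoate
Conditions: VO(acac)2 (5 mol %), t-BuOOH (1.5 equiv), CH2Cl2, 0 → 25 °C
Reagents that add atoms: tert-butyl hydroperoxide, CC(C)(C)OO
Why: Hydroxyl-directed vanadium/hydroperoxide epoxidation, in which the α-oriented C5 alkoxide binds vanadium and delivers oxygen to the α face of the trisubstituted alkene (bishomoallylic delivery), setting C2 and C3; the α-epoxide cannot be opened by the C5 hydroxyl because that would need a trans-fused oxolane.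

**Step 10**
Reactants: 24 (2R,3S,3aS,5R,7R,8S,8aR)-2,3-epoxy-5-hydroxy-2,5-dimethyl-8-(propan-2-yl)decahydroazulen-7-yl 3-(benzyloxy)-4-methoxybenzoate
Product: 25 (2R,3S,3aS,5R,7R,8S,8aR)-2,3-epoxy-5-hydroxy-2,5-dimethyl-8-(propan-2-yl)decahydroazulen-7-yl 3-hydroxy-4-methoxybenzoate
Conditions: H2 (1 atm), Pd/C, EtOAc, 25 °C
Reagents that add atoms: none
Why: Hydrogenolysis of the benzyl aryl ether under neutral conditions, to which the non-benzylic epoxide, the tertiary alcohol and the benzoate ester are inert.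

**Compound list**
1 | 4,4-dimethoxybutan-2-one | CC(=O)CC(OC)OC | starting material
2 | allylboronic acid pinacol ester | C=CCB1OC(C)(C)C(C)(C)O1 | starting material
3 | O-pinacolboryl ether of 4 (same carbinol configuration) | COC(OC)C[C@@](C)(OB1OC(C)(C)C(C)(C)O1)CC=C | intermediate
4 | (3S)-1,1-dimethoxy-3-methylhex-5-en-3-ol | COC(OC)C[C@@](C)(O)CC=C | intermediate
5 | secondary ozonide of 4 (3-substituted 1,2,4-trioxolane; carbinol centre as in 4, trioxolane carbon undefined) | COC(OC)C[C@@](C)(O)CC1OCOO1 | intermediate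
6 | (3S)-3-hydroxy-5,5-dimethoxy-3-methylpentanal | COC(OC)C[C@@](C)(O)CC=O | intermediate
7 | (E)-4-methylpent-2-ene | C/C=C/C(C)C | starting material
8 | (−)-B-methoxydiisopinocampheylborane (from (+)-α-pinene) | COB([C@H]1[C@H](C)[C@H]2C[C@@H](C1)C2(C)C)[C@H]1[C@H](C)[C@H]2C[C@@H](C1)C2(C)C | starting material
9 | (E)-4-methylpent-2-enylpotassium | [K+].[CH2-]/C=C/C(C)C | intermediate
10 | (E)-(4-methylpent-2-en-1-yl)diisopinocampheylborane | CC(C)/C=C/CB([C@H]1[C@H](C)[C@H]2C[C@@H](C1)C2(C)C)[C@H]1[C@H](C)[C@H]2C[C@@H](C1)C2(C)C | intermediate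
11 | O-diisopinocampheylboryl (borinate) ester of 12 at the C5 oxygen | COC(OC)C[C@@](C)(O)C[C@@H](OB([C@H]1[C@H](C)[C@H]2C[C@@H](C1)C2(C)C)[C@H]1[C@H](C)[C@H]2C[C@@H](C1)C2(C)C)[C@@H](C(C)C)C=C | intermediate
12 | (3S,5R,6S)-1,1-dimethoxy-3-methyl-6-(propan-2-yl)oct-7-ene-3,5-diol | COC(OC)C[C@@](C)(O)C[C@@H](O)[C@@H](C(C)C)C=C | intermediate
13 | but-3-en-2-one (methyl vinyl ketone) | CC(=O)C=C | starting material
14 | (3E,5S,6R,8S)-6,8-dihydroxy-10,10-dimethoxy-8-methyl-5-(propan-2-yl)dec-3-en-2-one | COC(OC)C[C@@](C)(O)C[C@@H](O)[C@@H](C(C)C)/C=C/C(C)=O | intermediate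
15 | N-(1-methoxyalkyl)-2,6-dimethylpyridinium triflate from 14, both hydroxyls as triethylsilyl ethers (acetal carbon undefined) | COC(C[C@@](C)(O[Si](CC)(CC)CC)C[C@@H](O[Si](CC)(CC)CC)[C@@H](C(C)C)/C=C/C(C)=O)[n+]1c(C)cccc1C.[O-]S(=O)(=O)C(F)(F)F | intermediate
16 | (3S,5R,6S,7E)-3-methyl-9-oxo-6-(propan-2-yl)-3,5-bis(triethylsilyloxy)dec-7-enal | O=CC[C@@](C)(O[Si](CC)(CC)CC)C[C@@H](O[Si](CC)(CC)CC)[C@@H](C(C)C)/C=C/C(C)=O | intermediate
17 | (triphenylphosphoranylidene)acetaldehyde | O=CC=P(c1ccccc1)(c1ccccc1)c1ccccc1 | starting material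
18 | (2E,5R,7R,8S,9E)-5-methyl-11-oxo-8-(propan-2-yl)-5,7-bis(triethylsilyloxy)dodeca-2,9-dienal | O=C/C=C/C[C@@](C)(O[Si](CC)(CC)CC)C[C@@H](O[Si](CC)(CC)CC)[C@@H](C(C)C)/C=C/C(C)=O | intermediate
19 | trans-fused hydroazulene carrying a β-lactone across C2 (O) and C3 (C=O) on the β face, 5,7-bis(triethylsilyl) ether (lactone carbons assigned tentatively; both are lost with CO2) | CC[Si](CC)(CC)O[C@@H]1C[C@](C)(O[Si](CC)(CC)CC)C[C@H]2[C@@H](C[C@]3(C)OC(=O)[C@H]23)[C@@H]1C(C)C | intermediate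
20 | (3aS,5R,7R,8S,8aR)-2,5-dimethyl-8-(propan-2-yl)-5,7-bis(triethylsilyloxy)-1,3a,4,5,6,7,8,8a-octahydroazulene | CC[Si](CC)(CC)O[C@@H]1C[C@](C)(O[Si](CC)(CC)CC)C[C@H]2[C@@H](CC(C)=C2)[C@@H]1C(C)C | intermediate
21 | (3aS,5R,7R,8S,8aR)-2,5-dimethyl-8-(propan-2-yl)-1,3a,4,5,6,7,8,8a-octahydroazulene-5,7-diol | O[C@@H]1C[C@](C)(O)C[C@H]2[C@@H](CC(C)=C2)[C@@H]1C(C)C | intermediate
22 | 3-(benzyloxy)-4-methoxybenzoic acid | COc1ccc(C(=O)O)cc1OCc1ccccc1 | starting material
23 | (3aS,5R,7R,8S,8aR)-5-hydroxy-2,5-dimethyl-8-(propan-2-yl)-1,3a,4,5,6,7,8,8a-octahydroazulen-7-yl 3-(benzyloxy)-4-methoxybenzoate | COc1ccc(C(=O)O[C@@H]2C[C@](C)(O)C[C@H]3[C@@H](CC(C)=C3)[C@@H]2C(C)C)cc1OCc1ccccc1 | intermediate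
24 | (2R,3S,3aS,5R,7R,8S,8aR)-2,3-epoxy-5-hydroxy-2,5-dimethyl-8-(propan-2-yl)decahydroazulen-7-yl 3-(benzyloxy)-4-methoxybenzoate | COc1ccc(C(=O)O[C@@H]2C[C@](C)(O)C[C@H]3[C@@H](C[C@@]4(C)O[C@@H]34)[C@@H]2C(C)C)cc1OCc1ccccc1 | intermediate
25 | (2R,3S,3aS,5R,7R,8S,8aR)-2,3-epoxy-5-hydroxy-2,5-dimethyl-8-(propan-2-yl)decahydroazulen-7-yl 3-hydroxy-4-methoxybenzoate | COc1ccc(C(=O)O[C@@H]2C[C@](C)(O)C[C@H]3[C@@H](C[C@@]4(C)O[C@@H]34)[C@@H]2C(C)C)cc1O | target

**Step count**
Total: 10 steps. Longest linear sequence: 10 steps (1 → 25); all other inputs (2, 7, 8, 13, 17, 22) are bought.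

**Steps most likely to fail**

Step 7 (carbene-catalysed double ring closure). The seven-ring homoenolate addition is unprecedented in intramolecular form and may lose to enal dimerisation or give the wrong C3a/C8a pair. The fallback sets out from aldehyde 16 and comes back at 20. Wittig reaction of 16 with Ph3P=CHOMe (from the phosphonium chloride and KN(SiMe3)2, THF, −78 → 0 °C) gives the enol ether (3E,5S,6R,8R)-11-methoxy-8-methyl-5-(propan-2-yl)-6,8-bis(triethylsilyloxy)undeca-3,10-dien-2-one F1 (E/Z mixture at the enol ether). Oxalic acid on wet SiO2 hydrolyses it to the one-carbon-longer aldehyde (4R,6R,7S,8E)-4-methyl-10-oxo-7-(propan-2-yl)-4,6-bis(triethylsilyloxy)undec-8-enal F2. Pyrrolidine/AcOH (enamine catalysis) then closes the seven-membered ring by intramolecular Michael addition to the keto-aldehyde (1S,2S,3S,4R,6R)-6-methyl-2-(2-oxopropyl)-3-(propan-2-yl)-4,6-bis(triethylsilyloxy)cycloheptane-1-carbaldehyde F3, whose aldehyde-bearing carbon can equilibrate to the trans isomer. McMurry coupling (TiCl3, Zn–Cu, DME, reflux) joins the aldehyde and ketone carbons to give 20, which is desilylated with Bu4NF to 21.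

Step 9 (face of the epoxidation). The seven-membered ring sits on the α side of the cyclopentene, so without effective delivery from the C5 hydroxyl the reagent would attack the β face. The fallback sets out from 20 (isolated before the fluoride treatment of step 7) and comes back at 24. NBS in aqueous DME forms the bromonium ion on the open β face and water opens it at the tertiary carbon from the α face, giving the bromohydrin (2R,3R,3aS,5R,7R,8S,8aS)-3-bromo-2,5-dimethyl-8-(propan-2-yl)-5,7-bis(triethylsilyloxy)decahydroazulen-2-ol F4. K2CO3 in MeOH closes it with inversion at C3 to the α-epoxide (2R,3S,3aS,5R,7R,8S,8aR)-2,3-epoxy-2,5-dimethyl-8-(propan-2-yl)-5,7-bis(triethylsilyloxy)decahydroazulene F5. Bu4NF gives the epoxy diol (2R,3S,3aS,5R,7R,8S,8aR)-2,3-epoxy-2,5-dimethyl-8-(propan-2-yl)decahydroazulene-5,7-diol F6, and DCC/DMAP acylation with 22 gives 24.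

Step 4 (cross-metathesis of a hindered vinyl group). The alkene is flanked by an isopropyl-bearing carbon and may react slowly or not at all. The fallback sets out from 12 and comes back at 14. Ozonolysis of 12 (O3, CH2Cl2, −78 °C; PPh3) gives the aldehyde (2R,3R,5S)-3,5-dihydroxy-7,7-dimethoxy-5-methyl-2-(propan-2-yl)heptanal F7, which is treated without purification with 1-(triphenylphosphoranylidene)propan-2-one in CH2Cl2 at 25 °C to give 14.

**Further compounds**
F1 | step 7 | (3E,5S,6R,8R)-11-methoxy-8-methyl-5-(propan-2-yl)-6,8-bis(triethylsilyloxy)undeca-3,10-dien-2-one | COC=CC[C@@](C)(O[Si](CC)(CC)CC)C[C@@H](O[Si](CC)(CC)CC)[C@@H](C(C)C)/C=C/C(C)=O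
F2 | step 7 | (4R,6R,7S,8E)-4-methyl-10-oxo-7-(propan-2-yl)-4,6-bis(triethylsilyloxy)undec-8-enal | O=CCC[C@@](C)(O[Si](CC)(CC)CC)C[C@@H](O[Si](CC)(CC)CC)[C@@H](C(C)C)/C=C/C(C)=O
F3 | step 7 | (1S,2S,3S,4R,6R)-6-methyl-2-(2-oxopropyl)-3-(propan-2-yl)-4,6-bis(triethylsilyloxy)cycloheptane-1-carbaldehyde | CC[Si](CC)(CC)O[C@@H]1C[C@](C)(O[Si](CC)(CC)CC)C[C@H](C=O)[C@@H](CC(C)=O)[C@@H]1C(C)C
F4 | step 9 | (2R,3R,3aS,5R,7R,8S,8aS)-3-bromo-2,5-dimethyl-8-(propan-2-yl)-5,7-bis(triethylsilyloxy)decahydroazulen-2-ol | CC[Si](CC)(CC)O[C@@H]1C[C@](C)(O[Si](CC)(CC)CC)C[C@H]2[C@@H](C[C@@](C)(O)[C@@H]2Br)[C@@H]1C(C)C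
F5 | step 9 | (2R,3S,3aS,5R,7R,8S,8aR)-2,3-epoxy-2,5-dimethyl-8-(propan-2-yl)-5,7-bis(triethylsilyloxy)decahydroazulene | CC[Si](CC)(CC)O[C@@H]1C[C@](C)(O[Si](CC)(CC)CC)C[C@H]2[C@@H](C[C@@]3(C)O[C@@H]23)[C@@H]1C(C)C
F6 | step 9 | (2R,3S,3aS,5R,7R,8S,8aR)-2,3-epoxy-2,5-dimethyl-8-(propan-2-yl)decahydroazulene-5,7-diol | O[C@@H]1C[C@](C)(O)C[C@H]2[C@@H](C[C@@]3(C)O[C@@H]23)[C@@H]1C(C)C
F7 | step 4 | (2R,3R,5S)-3,5-dihydroxy-7,7-dimethoxy-5-methyl-2-(propan-2-yl)heptanal | COC(OC)C[C@@](C)(O)C[C@@H](O)[C@@H](C(C)C)C=O
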